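**Retrosynthetic overview**

1. C3–Br comes from NBS on 2,5,6-tribromoindole, and C2–Br from exchange of the lactam oxygen of 5,6-dibromooxindole (POBr3); the pyrrole ring is aromatised last.
2. The oxindole comes by loss of CO2 from the oxindole-3-carboxylic acid, which is the Wolff ring-contraction product of 6,7-dibromo-3-diazoquinoline-2,4-dione.
3. The strategy rests on the C3–C3a bond of the five-membered ring. It must sit on the benzo carbon para to C6–Br, and a 1,2-shift of the ring carbon that already carries the C4 carbonyl can form it only there, whereas closure onto 3,4-dibromoaniline could take either ortho carbon.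
4. The diazodione comes from the 4-hydroxyquinolone (diazo transfer), this from Dieckmann closure of an N-malonyl anthranilate, and the anthranilate from the symmetric 4,5-dibromophthalic anhydride by Curtius nitrogen insertion.
5. Ring order: benzene ring bought; transient oxazinedione; six-membered lactam; contraction to the five-membered lactam; pyrrole.

Key step: step 6

Remark: the target is planar and has no stereocentre, so no stereocontrol is needed. The only stereocentre on the way (C3 of 14) forms racemic and is removed in step 7.

**Route**

Step 1
Reactants: 1 4,5-dibromophthalic anhydride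
Product: 5 6,7-dibromo-2H-3,1-benzoxazine-2,4(1H)-dione (6,7-dibromoisatoic anhydride), via acyl azide silyl ester 2 (not isolated), via isocyanato silyl ester 3 (not isolated), via N-silyl benzoxazinedione 4 (not isolated)
Conditions: TMSN3 (1.05 equiv), PhMe, 90 °C; then EtOH, rt
Reagents that add atoms: trimethylsilyl azide, C[Si](C)(C)N=[N+]=[N-]
Why: Azide opens the anhydride to the acyl azide silyl ester, which undergoes Curtius rearrangement at this temperature, the isocyanate is captured by the neighbouring silyl ester and ethanol removes the silyl group; the two anhydride carbonyls are equivalent, so only one isomer can form (Curtius nitrogen insertion into a cyclic anhydride).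

Step 2
Reactants: 5 6,7-dibromo-2H-3,1-benzoxazine-2,4(1H)-dione
Product: 6 methyl 2-amino-4,5-dibromobenzoate
Conditions: MeOH, DMAP (0.1 equiv), 65 °C
Reagents that add atoms: methanol, CO
Why: Methanol adds to the aroyl carbonyl C4 under nucleophilic catalysis and the N-carboxy group left behind loses CO2 (alcoholysis of an isatoic anhydride to an anthranilate ester).

Step 3
Reactants: 6 methyl 2-amino-4,5-dibromobenzoate; 7 methyl malonyl chloride (methyl 3-chloro-3-oxopropanoate)
Product: 8 methyl 4,5-dibromo-2-(3-methoxy-3-oxopropanamido)benzoate
Conditions: pyridine (1.5 equiv), CH2Cl2, 0 °C → rt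
Reagents that add atoms: none
Why: N-acylation of the aniline by an acid chloride (amide formation), which should go cleanly even with the weakly nucleophilic dibromoanthranilate nitrogen, pyridine taking up the HCl.

Step 4
Reactants: 8 methyl 4,5-dibromo-2-(3-methoxy-3-oxopropanamido)benzoate
Product: 11 6,7-dibromo-4-hydroxyquinolin-2(1H)-one, via quinolone methyl ester 9 (not isolated), via quinolone carboxylic acid 10 (not isolated)
Conditions: NaOMe (2.5 equiv), MeOH, 65 °C; then 2 M aq NaOH, 100 °C; then conc. HCl to pH 1, 90 °C
Reagents that add atoms: none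
Why: The malonamide carbanion attacks the aryl ester in a Dieckmann condensation (6-exo-trig C-acylation) that closes the six-membered lactam, and saponification followed by acid-promoted decarboxylation of the β-keto acid frees C3 for diazo transfer.

Step 5
Reactants: 11 6,7-dibromo-4-hydroxyquinolin-2(1H)-one
Product: 12 6,7-dibromo-3-diazoquinoline-2,4(1H,3H)-dione
Conditions: p-ABSA (1.2 equiv), Et3N (2 equiv), DMF, 0 °C → rt
Reagents that add atoms: 4-acetamidobenzenesulfonyl azide, CC(=O)Nc1ccc(cc1)S(=O)(=O)N=[N+]=[N-]
Why: Regitz diazo transfer, in which the enolate of the cyclic β-keto amide attacks the terminal nitrogen of the sulfonyl azide and the adduct collapses to the 2-diazo-1,3-dicarbonyl compound and the sulfonamide.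

Step 6
Reactants: 12 6,7-dibromo-3-diazoquinoline-2,4(1H,3H)-dione
Product: 14 rac-5,6-dibromo-2-oxoindoline-3-carboxylic acid, via ketene 13 (not isolated)
Conditions: hν (365 nm LED), THF–H2O 4:1, Ar, 15 °C; cold extractive isolation
Reagents that add atoms: water, O
Why: Excitation expels N2 and, because the ring holds the diazo group syn-periplanar to the C4 ketone, the aryl carbon C4a shifts from C4 to C3 in concert with nitrogen loss (or through a short-lived singlet acylcarbene); this is the Wolff rearrangement of a cyclic 2-diazo-1,3-dicarbonyl compound, a known reaction type for 3-diazoquinoline-2,4-diones. The shift forms C3–C3a and turns the six-membered lactam into the five-membered lactam of the oxindole by a 1,2-shift ring contraction, not by a chain-end cyclisation, and the ketene 13 is captured by water as the malonic-type acid. The C3 stereocentre of 14 forms racemic under no control, which does not matter because it is enolisable and becomes CH2 in step 7. The selectivity needed is migration of C4a and not of N1; the amide nitrogen is held back by its conjugation with C2=O and its poor migratory aptitude, while an aryl group on a ketone carbonyl migrates readily. Since the migrating carbon is the one that already bore the carbonyl, the bromines can only arrive at C5 and C6, and 365 nm light lies outside the aryl bromide absorption, so photodebromination should not compete.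

Step 7
Reactants: 14 rac-5,6-dibromo-2-oxoindoline-3-carboxylic acid
Product: 15 5,6-dibromoindolin-2-one (5,6-dibromooxindole)
Conditions: 1,4-dioxane–1 M aq HCl, 90 °C
Reagents that add atoms: none
Why: Thermal decarboxylation of a malonic half-amide through a six-membered cyclic transition state gives the lactam enol, which tautomerises to the oxindole.

Step 8
Reactants: 15 5,6-dibromoindolin-2-one
Product: 17 2,5,6-tribromo-1H-indole, via indolyl dibromophosphate 16 (not isolated)
Conditions: POBr3 (1.5 equiv), imidazole (1.2 equiv), ClCH2CH2Cl, 80 °C; then ice-cold aq NaHCO3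
Reagents that add atoms: phosphorus oxybromide, O=P(Br)(Br)Br
Why: Deoxybromination of a lactam, in which the 2-hydroxyindole tautomer is O-phosphorylated and bromide displaces the phosphate at C2 by addition–elimination to give the aromatic 2-bromoindole, the known conversion of oxindoles into 2-bromoindoles.

Step 9
Reactants: 17 2,5,6-tribromo-1H-indole
Product: 18 2,3,5,6-tetrabromo-1H-indole
Conditions: NBS (1.0 equiv), DMF, 0 °C, dark
Reagents that add atoms: N-bromosuccinimide, O=C1CCC(=O)N1Br
Why: Electrophilic aromatic bromination at C3, the most nucleophilic position of the indole, while C2 is blocked and the benzo ring is deactivated by two bromines, so one equivalent should stop at the tetrabromide.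

**Compound list**

1 | 4,5-dibromophthalic anhydride | O=C1OC(=O)c2cc(Br)c(Br)cc12 | starting material
2 | trimethylsilyl 2-(azidocarbonyl)-4,5-dibromobenzoate | C[Si](C)(C)OC(=O)c1cc(Br)c(Br)cc1C(=O)N=[N+]=[N-] | intermediate
3 | trimethylsilyl 4,5-dibromo-2-isocyanatobenzoate | C[Si](C)(C)OC(=O)c1cc(Br)c(Br)cc1N=C=O | intermediate
4 | 6,7-dibromo-1-(trimethylsilyl)-2H-3,1-benzoxazine-2,4(1H)-dione | C[Si](C)(C)N1C(=O)OC(=O)c2cc(Br)c(Br)cc12 | intermediate
5 | 6,7-dibromo-2H-3,1-benzoxazine-2,4(1H)-dione | O=C1Nc2cc(Br)c(Br)cc2C(=O)O1 | intermediate
6 | methyl 2-amino-4,5-dibromobenzoate | COC(=O)c1cc(Br)c(Br)cc1N | intermediate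
7 | methyl malonyl chloride (methyl 3-chloro-3-oxopropanoate) | COC(=O)CC(Cl)=O | starting material
8 | methyl 4,5-dibromo-2-(3-methoxy-3-oxopropanamido)benzoate | COC(=O)CC(=O)Nc1cc(Br)c(Br)cc1C(=O)OC | intermediate
9 | methyl 6,7-dibromo-4-hydroxy-2-oxo-1,2-dihydroquinoline-3-carboxylate | COC(=O)C1=C(O)c2cc(Br)c(Br)cc2NC1=O | intermediate
10 | 6,7-dibromo-4-hydroxy-2-oxo-1,2-dihydroquinoline-3-carboxylic acid | OC(=O)C1=C(O)c2cc(Br)c(Br)cc2NC1=O | intermediate
11 | 6,7-dibromo-4-hydroxyquinolin-2(1H)-one | O=C1C=C(O)c2cc(Br)c(Br)cc2N1 | intermediate
12 | 6,7-dibromo-3-diazoquinoline-2,4(1H,3H)-dione | [N-]=[N+]=C1C(=O)Nc2cc(Br)c(Br)cc2C1=O | intermediate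
13 | 5,6-dibromo-3-(oxomethylidene)indolin-2-one (ketene) | O=C=C1C(=O)Nc2cc(Br)c(Br)cc12 | intermediate
14 | rac-5,6-dibromo-2-oxoindoline-3-carboxylic acid (C3 racemic, enolisable) | OC(=O)C1C(=O)Nc2cc(Br)c(Br)cc12 | intermediate
15 | 5,6-dibromoindolin-2-one | O=C1Cc2cc(Br)c(Br)cc2N1 | intermediate
16 | 5,6-dibromo-1H-indol-2-yl phosphorodibromidate | O=P(Br)(Br)Oc1cc2cc(Br)c(Br)cc2[nH]1 | intermediate
17 | 2,5,6-tribromo-1H-indole | Brc1cc2cc(Br)[nH]c2cc1Br | intermediate
18 | 2,3,5,6-tetrabromo-1H-indole | Brc1cc2[nH]c(Br)c(Br)c2cc1Br | target

**Step count**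

Total steps: 9. Longest linear sequence: 9 steps (from 1 to 18).

**Steps most likely to fail**

Step 6. The excited diazodione may lose nitrogen without rearranging, so that the carbene inserts into the O–H bond of water, or the acid may decarboxylate and degrade during isolation. The fallback avoids the diazodione and keeps the regiochemistry fixed by the carbonyl-bearing ring carbon. It sets out from 5 and comes back at 15.
- Compound 5 would be opened with N,O-dimethylhydroxylamine hydrochloride and Et3N in refluxing aqueous EtOH to 2-amino-4,5-dibromo-N-methoxy-N-methylbenzamide F1.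
- Excess MeMgBr in THF at 0 °C should give 1-(2-amino-4,5-dibromophenyl)ethan-1-one F2.
- Oxidation of the acetyl group with I2/TBHP in DMSO at 80 °C (C–H oxidation followed by lactamisation) should give 5,6-dibromoindoline-2,3-dione F3.
- Hydrazine hydrate would form 5,6-dibromo-3-hydrazinylideneindolin-2-one F4, which on further heating at 130 °C undergoes Wolff–Kishner reduction to 15.

Step 8. Deoxybromination may stall at the phosphorylated lactam, and the 2-bromoindole may oligomerise or revert to the lactam under the acidic conditions and on work-up. The fallback installs the C2 bromine together with a C3 carbon substituent that stabilises the ring. It sets out from 15 and comes back at 18.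
- Vilsmeier haloformylation of 15 with POBr3/DMF in CHCl3 (0 °C to reflux) should give 2,5,6-tribromo-1H-indole-3-carbaldehyde F5.
- Pinnick oxidation (NaClO2, NaH2PO4, 2-methyl-2-butene, t-BuOH–H2O) should give 2,5,6-tribromo-1H-indole-3-carboxylic acid F6.
- NBS with NaHCO3 in DMF at rt should replace the carboxyl group by bromine through ipso attack at C3 and loss of CO2, giving 18 directly.

Step 1. The Curtius rearrangement may be incomplete, or a second equivalent of azide may attack the oxazinedione and lead on to a benzimidazolone. The fallback reaches the anthranilate by the classical imide route. It sets out from 1 and comes back at 6.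
- A urea melt at 140 °C would convert 1 into 4,5-dibromophthalimide F7.
- Hofmann rearrangement with one equivalent of NaOCl in aq NaOH (0 → 80 °C, then acidification to pH 4) should give 2-amino-4,5-dibromobenzoic acid F8 as a single isomer, since the imide is symmetric.
- Esterification with SOCl2 in MeOH at reflux gives 6.

**Further compounds**

F1 | step 6 | 2-amino-4,5-dibromo-N-methoxy-N-methylbenzamide | CON(C)C(=O)c1cc(Br)c(Br)cc1N
F2 | step 6 | 1-(2-amino-4,5-dibromophenyl)ethan-1-one | CC(=O)c1cc(Br)c(Br)cc1N
F3 | step 6 | 5,6-dibromoindoline-2,3-dione | O=C1Nc2cc(Br)c(Br)cc2C1=O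
F4 | step 6 | 5,6-dibromo-3-hydrazinylideneindolin-2-one | NN=C1C(=O)Nc2cc(Br)c(Br)cc12
F5 | step 8 | 2,5,6-tribromo-1H-indole-3-carbaldehyde | O=Cc1c(Br)[nH]c2cc(Br)c(Br)cc12
F6 | step 8 | 2,5,6-tribromo-1H-indole-3-carboxylic acid | OC(=O)c1c(Br)[nH]c2cc(Br)c(Br)cc12
F7 | step 1 | 4,5-dibromophthalimide | O=C1NC(=O)c2cc(Br)c(Br)cc12
F8 | step 1 | 2-amino-4,5-dibromobenzoic acid | Nc1cc(Br)c(Br)cc1C(O)=O
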